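## The problem

Compound 16 is a flavonol, a 2-aryl-3-hydroxy-4H-chromen-4-one. Ring A (C4a, C5 to C8, C8a) is fused to the pyranone ring C, ring B is the 4-hydroxyphenyl group on C2, and ring A carries oxygen on C5, C6 and C7, so that only C8 bears hydrogen. The molecule has no stereocentre and no other stereochemical element, so nothing has to be set or relayed; the difficulties are regiochemical and concern functional-group tolerance. The first task is to place the three neighbouring oxygens on C5, C6 and C7 and not on C5, C7 and C8. These two patterns differ only in which ortho oxygen of the ring A ketone closes ring C. The second task is to tell O7 from O3, O5, O6 and O4′, because only O7 carries the sulfate. The third is lability: an aryl sulfate monoester is lost in strong protic or Lewis acid, and the bare 5,6-dihydroxy ring A is oxidised easily in base and air, so the sulfate must come late and be followed only by mild operations. The feature that invites a short convergent assembly is C4, a carbonyl carbon with no substituent of its own, lying between C4a of ring A and the oxygen-bearing C3. It can be brought in as carbon monoxide 7, linking an aryl iodide (ring A) to the α-carbon of an α-alkoxy ketone (C3, C2 and ring B); ring C then closes by addition of O1 to the C2 carbonyl.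

## Retrosynthesis

**Sulfate and temporary groups (16 ⇒ 15 ⇒ 14).** The four acetyl C–O bonds of 16 are cut first, giving sulfate tetraacetate 15, and then the O7–S bond, giving phenol 14 with a single free hydroxyl. Acetates are preferred to ethers on O3, O5, O6 and O4′ because they leave by ammonolysis, to which a sulfate monoanion is inert. Any ether would need acid, Lewis acid or a further protecting-group exchange after the sulfate is in place. The forward steps ask only for O-sulfation of the one free phenol and a deacylation with oxygen excluded.

**Singling out O7 (14 ⇒ 13 ⇒ 12).** Re-forming the acetyl–O7 bond leads to pentaacetate 13, and removing all five acetyl groups leads to pentaol 12. The neighbouring choice, a distinct group carried on O7 from the start, is rejected. O5 and O7 stem from the two equivalent oxygens of a symmetric phenol, and distinguishing them early would destroy the symmetry that makes the ring A building block unambiguous. In the flavone O7 is electronically unique: it is para to the C4 carbonyl through ring A, so its acetate is the best acyl donor. The forward reaction must remove that one acetate with a soft nucleophile and leave the 3-, 5-, 6- and 4′-acetates.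

**Ether cleavage (12 ⇒ 11).** Five O–CH3 bonds are restored, giving pentamethyl ether 11. Methyl ethers are chosen over benzyl ethers because ring A then comes from the commercial phenol 1 and the ketone from 4 and 5 in one step. The price is one exhaustive Lewis-acid demethylation, placed before the sulfate exists. The 5,6,7 pattern is the favoured side of the acid-promoted ring switch, so the cleavage should not scramble ring A.

**Ring C (11 ⇒ 10 ⇒ 9 ⇒ 8).** Cutting O1–C2 with formal addition of water gives hemiketal 10 and its open form, phenol diketone 9. Masking O1 as a methoxymethyl ether gives diketone 8. This cut keeps every carbon of the flavonol in one chain and leaves a classical acid cyclodehydration as the forward step. Only O1 is unmasked by acid, since O5 stays a methyl ether, and this fixes the 5,6,7 pattern.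

**Key disconnection (8 ⇒ 3 + 7 + 6).** Both bonds to C4 are cut, C4a–C4 and C3–C4, so that C4 becomes carbon monoxide 7 and the rest falls into aryl iodide 3 and α-methoxy ketone 6. Two neighbouring cuts are less direct:
- Cutting only C3–C4 would need a separate ring A carboxylic acid derivative.
- Cutting C2–C3 would need an ortho-hydroxy ω-methoxyacetophenone of ring A and an acyl-transfer rearrangement.

The three-component cut takes ring A straight from an iodophenol. The forward reaction must insert CO before the C–C coupling, acylate the enolate on carbon and not on oxygen, and tolerate two ortho substituents on the aryl iodide.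

**Building blocks (3 ⇒ 2 ⇒ 1; 6 ⇒ 4 + 5).** The O–CH2 bond of 3 leads to iodophenol 2 and the C–I bond to 3,4,5-trimethoxyphenol 1, whose two free ring positions are equivalent, so iodination can give only one mono-iodide. Ketone 6 is cut at the aryl–carbonyl bond into anisole 4 and methoxyacetyl chloride 5, a para-selective Friedel–Crafts acylation in the forward direction.

## Roads not taken

**Alternative 1:** Ring A is cut at C4a–C5. This leads to keto ester A2, a 4-pyranone of the kojic acid A3 type that already holds ring C, ring B and a β-keto ester side chain on the future C8a.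
- Forward key step: Mg(OMe)2 would form the dienolate, whose ring carbon (the future C4a) attacks the ester carbon with loss of methoxide, and enolisation would give A1 with ring A aromatic.
- Merit: A1 emerges with exactly the pattern the end game wants. O3, O6 and O4′ are benzylated, and of the 5,7-diol only the unchelated 7-hydroxyl is reactive. Sulfation and a neutral hydrogenolysis would finish the synthesis in two steps. Here this road is better than the chosen one, which needs acetylation, selective deacetylation and a basic final step.
- Weak points: A2 is far from simple. From A3 it needs arylation of a ring carbon, two benzylations and extension of the hydroxymethyl arm into an α-benzyloxy β-keto ester, a long linear sequence. The closure asks a ring carbon of a pyranone dienolate to be acylated in competition with the more acidic CH2 and CH(OBn) positions and with O-acylation, a reaction without close precedent on this substrate class.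
- Comparison: against the better end game the chosen plan sets a key reaction of known type and a complete carbon skeleton four steps from three commercial compounds.

**Alternative 2:** The C6 oxygen is introduced as a C8 oxygen and ring C is then switched.
- Forward sequence: kaempferol A7 is methylated to the 5-hydroxy trimethyl ether A6, and Elbs oxidation (K2S2O8, aqueous alkali) para to the 5-hydroxyl gives A5.
- Forward key step: hot HI in acetic acid cleaves the ethers to A8, opens ring C and recloses it through the former O5, forming a new O1–C2 bond and delivering A4, which is identical with 12.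
- Merit: it reaches the stage of 12 in three steps, against six in the chosen plan, without palladium or CO. In step count it is clearly better.
- Weak points: the Elbs oxidation typically stops at low conversion. The ring switch is an equilibrium through the open diketone, so A4 must be separated from residual A8, two pentahydroxy isomers that are hard to tell apart. Refluxing HI is hard on a pyrogallol-type ring. The route also depends on buying the flavonol skeleton.
- Comparison: from A4 onward the end game is the same as from 12, so nothing is gained there. The chosen plan sets against the shorter count a ring A pattern proved by construction from a symmetric phenol and steps of predictable conversion.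

**Alternative 3:** Ring C is cut at C3–C4, leading to dialdehyde A10.
- Forward key step: a carbene generated from a thiazolium salt and NEt3 turns the aromatic aldehyde into an acyl anion equivalent that adds to the aliphatic aldehyde, closing ring C as the acyloin A9.
- Merit: the step is metal-free, closes the ring directly and delivers O3 as a free hydroxyl already distinguished from the methyl ethers.
- Weak points: the α-aryl α-aryloxy acetaldehyde of A10 is highly enolisable and prone to loss of the phenoxide and to aldol reactions. The carbene normally engages the more reactive aliphatic aldehyde first, which would give the regioisomeric acyloin. A9 is one oxidation level too low and needs a dehydrogenation before the stage of 11 or 12. Making A10 requires alkylating a hindered salicylaldehyde with a masked α-halo arylacetaldehyde.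
- Comparison: the chosen plan arrives at the flavonol oxidation level directly, from precursors made in one or two steps, and needs no fragile aldehyde.

Key step: step 4

Remark on the chemistry: 16 is drawn as the free hydrogen sulfate; it is assumed that 15 and 16 are handled as their pyridinium and ammonium salts, and names and SMILES refer to the neutral acid forms.

## Route

Step 1
Reactants: 1 3,4,5-trimethoxyphenol
Product: 2 2-iodo-3,4,5-trimethoxyphenol
Conditions: N-iodosuccinimide (1.0 equiv), MeCN, −20 → 0 °C, dark
Reagents that add atoms: N-iodosuccinimide, O=C1CCC(=O)N1I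
Why: Electrophilic aromatic iodination of an activated phenol; the two free ring positions of 1 are equivalent by symmetry and each is ortho to the hydroxyl, so only one mono-iodide can form, and one equivalent of reagent at low temperature should hold back a second iodination and oxidation of the ring.

Step 2
Reactants: 2 2-iodo-3,4,5-trimethoxyphenol
Product: 3 2-iodo-3,4,5-trimethoxy-1-(methoxymethoxy)benzene
Conditions: MOMCl, i-Pr2NEt, CH2Cl2, 0 °C → rt
Reagents that add atoms: chloromethyl methyl ether, COCCl
Why: O-alkylation of the phenol to a methoxymethyl acetal; the acetal withstands the basic carbonylation of step 4 and is cleaved by the acid of step 5, and the small electrophile tolerates the neighbouring iodine.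

Step 3
Reactants: 4 anisole, 5 methoxyacetyl chloride
Product: 6 2-methoxy-1-(4-methoxyphenyl)ethanone
Conditions: AlCl3, CH2Cl2, −10 → 0 °C; ice/aq. HCl quench
Reagents that add atoms: none
Why: Friedel–Crafts acylation; the methoxy group of anisole directs the acylium ion to the para position, and low temperature should limit loss of CO from the α-methoxy acylium ion and ether cleavage by AlCl3.

Step 4
Reactants: 3 2-iodo-3,4,5-trimethoxy-1-(methoxymethoxy)benzene, 7 carbon monoxide, 6 2-methoxy-1-(4-methoxyphenyl)ethanone
Product: 8 2-methoxy-1-(4-methoxyphenyl)-3-[2,3,4-trimethoxy-6-(methoxymethoxy)phenyl]propane-1,3-dione (racemic at the central carbon)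
Conditions: Pd(dba)2 (5 mol %), 4,5-bis(diphenylphosphino)-9,9-dimethylxanthene (6 mol %), CO (1 atm), K3PO4 (3 equiv), 6 (1.5 equiv), 1,4-dioxane, 80 °C; aq. NH4Cl work-up
Reagents that add atoms: none
Why: This is a palladium-catalysed carbonylative α-arylation of a ketone, the known three-component reaction of aryl iodides, CO and ketone enolates that gives 1,3-diketones. Zerovalent palladium inserts into the C4a–I bond of 3, CO coordinates and the aryl group migrates onto it, which forms C4a–C4 in an aroyl complex of divalent palladium. The potassium enolate of 6, generated by K3PO4, replaces iodide on the metal, and reductive elimination of the aroyl and carbon-bound enolate ligands forms C3–C4 and returns zerovalent palladium. No ring is closed, and the one new stereocentre, the CH(OMe) carbon that becomes C3, is formed racemic, is enolisable and is erased in step 5, so it needs no control. Three selectivities are needed: CO insertion before coupling (otherwise direct α-arylation results), acylation of the enolate on carbon and not on oxygen, and a single acylation. The first is secured by the two ortho oxygen substituents and the electron-rich ring of 3, which slow direct aryl–enolate coupling and speed aryl migration to CO, together with the wide bite angle of the diphosphine, which favours the acyl pathway at one atmosphere of CO. The second and third are secured because 8 is more acidic than 6 and is drained off as its potassium 1,3-diketonate, which is hindered at its central carbon, resists further acylation and returns 8 on mild acidic work-up.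

Step 5
Reactants: 8 2-methoxy-1-(4-methoxyphenyl)-3-[2,3,4-trimethoxy-6-(methoxymethoxy)phenyl]propane-1,3-dione
Product: 11 3,5,6,7-tetramethoxy-2-(4-methoxyphenyl)-4H-chromen-4-one, via free phenol diketone 9 (not isolated), via 2-hydroxyflavanone hemiketal 10 (not isolated)
Conditions: conc. HCl, MeOH, 60 °C
Reagents that add atoms: none
Why: Acid-catalysed acetal cleavage frees the O1 phenol (9), which adds 6-exo-trig to the C2 carbonyl to give hemiketal 10, and acid-catalysed dehydration to the aromatic 4-pyranone follows (the classical cyclodehydration of ortho-hydroxy dibenzoylmethanes); because O5 remains a methyl ether only O1 can close the ring, which fixes the 5,6,7 pattern, and the stereocentres of 8 and 10 disappear.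

Step 6
Reactants: 11 3,5,6,7-tetramethoxy-2-(4-methoxyphenyl)-4H-chromen-4-one
Product: 12 3,5,6,7-tetrahydroxy-2-(4-hydroxyphenyl)-4H-chromen-4-one (6-hydroxykaempferol)
Conditions: BBr3 (excess), CH2Cl2, −78 °C → rt, Ar; MeOH then H2O at 0 °C
Reagents that add atoms: none
Why: Lewis-acid cleavage of aryl methyl ethers, in which bromide attacks the methyl group of each boron-complexed ether; the 3- and 5-methoxy groups are helped by chelation to the C4 carbonyl, excess reagent with warming should take the 6-, 7- and 4′-groups, and the 5,6,7-trihydroxy pattern is the favoured side of the acid ring switch, so no rearrangement is expected; the air-sensitive pentaol is carried on at once.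

Step 7
Reactants: 12 3,5,6,7-tetrahydroxy-2-(4-hydroxyphenyl)-4H-chromen-4-one
Product: 13 2-(4-acetoxyphenyl)-4-oxo-4H-chromene-3,5,6,7-tetrayl tetraacetate
Conditions: Ac2O, pyridine, DMAP (cat.), rt
Reagents that add atoms: acetic anhydride, CC(=O)OC(C)=O
Why: Exhaustive O-acetylation under nucleophilic catalysis; DMAP is included for the hydrogen-bonded 5-hydroxyl, and the pentaacetate is a stable, purifiable form of the oxidation-prone pentaol.

Step 8
Reactants: 13 2-(4-acetoxyphenyl)-4-oxo-4H-chromene-3,5,6,7-tetrayl tetraacetate
Product: 14 2-(4-acetoxyphenyl)-7-hydroxy-4-oxo-4H-chromene-3,5,6-triyl triacetate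
Conditions: PhSH (1.1 equiv), imidazole (cat.), N-methyl-2-pyrrolidone, 0 °C
Reagents that add atoms: none
Why: Chemoselective thiolysis of an aryl acetate (acyl transfer to thiophenol under imidazole catalysis), a known way to single out the 7-acetate of peracetylated flavones and flavonols; O7 is para to the C4 carbonyl, so its phenoxide is the best leaving group, and low temperature with little base should spare the 4′-acetate and suppress acetyl shift from O6.

Step 9
Reactants: 14 2-(4-acetoxyphenyl)-7-hydroxy-4-oxo-4H-chromene-3,5,6-triyl triacetate
Product: 15 2-(4-acetoxyphenyl)-4-oxo-7-(sulfooxy)-4H-chromene-3,5,6-triyl triacetate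
Conditions: SO3·pyridine (excess), DMF, rt
Reagents that add atoms: sulfur trioxide–pyridine complex, O=S(=O)([O-])[n+]1ccccc1
Why: O-sulfation of a phenol by transfer of SO3 from its amine complex; 14 has one free hydroxyl, so the sulfate can enter only at O7, and a medium without strong base should keep the acetates in place.

Step 10
Reactants: 15 2-(4-acetoxyphenyl)-4-oxo-7-(sulfooxy)-4H-chromene-3,5,6-triyl triacetate
Product: 16 3,5,6-trihydroxy-2-(4-hydroxyphenyl)-4-oxo-4H-chromen-7-yl hydrogen sulfate (target)
Conditions: NH3 (7 M in MeOH), degassed, 0 °C → rt, Ar; reversed-phase chromatography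
Reagents that add atoms: none
Why: Ammonolysis of the four aryl and enol acetates; an aryl sulfate monoanion is not attacked by ammonia or methoxide under these conditions, so the O7–S bond should survive, and exclusion of oxygen protects the 5,6-dihydroxy ring while it is present as phenoxide.

## Compound list

1 | 3,4,5-trimethoxyphenol | COc1cc(O)cc(OC)c1OC | starting material
2 | 2-iodo-3,4,5-trimethoxyphenol | COc1cc(O)c(I)c(OC)c1OC | intermediate
3 | 2-iodo-3,4,5-trimethoxy-1-(methoxymethoxy)benzene | COCOc1cc(OC)c(OC)c(OC)c1I | intermediate
4 | anisole (methoxybenzene) | COc1ccccc1 | starting material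
5 | methoxyacetyl chloride | COCC(=O)Cl | starting material
6 | 2-methoxy-1-(4-methoxyphenyl)ethanone | COCC(=O)c1ccc(OC)cc1 | intermediate
7 | carbon monoxide | [C-]#[O+] | starting material
8 | 2-methoxy-1-(4-methoxyphenyl)-3-[2,3,4-trimethoxy-6-(methoxymethoxy)phenyl]propane-1,3-dione (racemic) | COCOc1cc(OC)c(OC)c(OC)c1C(=O)C(OC)C(=O)c1ccc(OC)cc1 | intermediate
9 | 1-(6-hydroxy-2,3,4-trimethoxyphenyl)-2-methoxy-3-(4-methoxyphenyl)propane-1,3-dione (racemic, not isolated) | COc1ccc(C(=O)C(OC)C(=O)c2c(O)cc(OC)c(OC)c2OC)cc1 | intermediate
10 | 2-hydroxy-3,5,6,7-tetramethoxy-2-(4-methoxyphenyl)chroman-4-one (mixture of racemic diastereomers, not isolated) | COc1ccc(C2(O)Oc3cc(OC)c(OC)c(OC)c3C(=O)C2OC)cc1 | intermediate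
11 | 3,5,6,7-tetramethoxy-2-(4-methoxyphenyl)-4H-chromen-4-one | COc1ccc(-c2oc3cc(OC)c(OC)c(OC)c3c(=O)c2OC)cc1 | intermediate
12 | 3,5,6,7-tetrahydroxy-2-(4-hydroxyphenyl)-4H-chromen-4-one (6-hydroxykaempferol) | O=c1c(O)c(-c2ccc(O)cc2)oc2cc(O)c(O)c(O)c12 | intermediate
13 | 2-(4-acetoxyphenyl)-4-oxo-4H-chromene-3,5,6,7-tetrayl tetraacetate | CC(=O)Oc1ccc(-c2oc3cc(OC(C)=O)c(OC(C)=O)c(OC(C)=O)c3c(=O)c2OC(C)=O)cc1 | intermediate
14 | 2-(4-acetoxyphenyl)-7-hydroxy-4-oxo-4H-chromene-3,5,6-triyl triacetate | CC(=O)Oc1ccc(-c2oc3cc(O)c(OC(C)=O)c(OC(C)=O)c3c(=O)c2OC(C)=O)cc1 | intermediate
15 | 2-(4-acetoxyphenyl)-4-oxo-7-(sulfooxy)-4H-chromene-3,5,6-triyl triacetate | CC(=O)Oc1ccc(-c2oc3cc(OS(=O)(=O)O)c(OC(C)=O)c(OC(C)=O)c3c(=O)c2OC(C)=O)cc1 | intermediate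
16 | 3,5,6-trihydroxy-2-(4-hydroxyphenyl)-4-oxo-4H-chromen-7-yl hydrogen sulfate | O=c1c(O)c(-c2ccc(O)cc2)oc2cc(OS(=O)(=O)O)c(O)c(O)c12 | target

## Step count and least certain steps

Total step count: 10. Longest linear sequence: 9 steps (steps 1, 2, 4, 5, 6, 7, 8, 9 and 10, from 1); step 3 is a one-step side branch that joins at step 4.

**Step 4 (key step).**
- Risk: slow capture of the hindered, electron-rich aroylpalladium intermediate by the enolate. Reduction of the C–I bond, acylation of the enolate on oxygen, coupling without CO, or base-induced self-condensation of the α-methoxy ketone could then take over.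
- Fallback: it forms the same two bonds one after the other by polar chemistry, sets out from 3 and returns at 8. Iodine–magnesium exchange with i-PrMgCl·LiCl (THF, −20 °C) gives [2,3,4-trimethoxy-6-(methoxymethoxy)phenyl]magnesium chloride F1. Carboxylation with CO2 and a mild acidic work-up give 2,3,4-trimethoxy-6-(methoxymethoxy)benzoic acid F2, which forms C4a–C4. 1,1′-Carbonyldiimidazole in THF converts F2 into (1H-imidazol-1-yl)[2,3,4-trimethoxy-6-(methoxymethoxy)phenyl]methanone F3. Claisen-type C-acylation of 6, deprotonated with LiN(SiMe3)2 (2 equiv, THF, −78 → 0 °C), by F3 forms C3–C4 and gives 8.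

**Step 8.**
- Risk: shift of the acetyl group from O6 to the freed O7 phenoxide followed by further thiolysis, or competing loss of the 4′-acetate, because the 6-acetate is directly next to the reacting site. A mixture of partially acetylated phenols would result.
- Fallback: it traps the phenoxide instead of leaving it free, sets out from 13 and returns at 14. BnBr, K2CO3 and KI (cat.) in refluxing acetone exchange the 7-acetate for a benzyl ether as soon as the phenoxide appears, giving 2-(4-acetoxyphenyl)-7-(benzyloxy)-4-oxo-4H-chromene-3,5,6-triyl triacetate F4, a neutral compound that can be purified. Hydrogenolysis (H2, 10% Pd/C, EtOAc, rt) then releases 14 under neutral conditions, in which acyl shift is slow.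

**Step 9.**
- Risk: sluggish sulfation of the acidic, weakly nucleophilic 7-phenol beside the 6-acetate, acetyl migration during a long reaction time, and loss of material because the ionic product cannot be purified before the last step.
- Fallback: it uses a masked sulfate, sets out from 14 and returns at 15. 2,2,2-Trichloroethyl chlorosulfate with DMAP and Et3N (THF, 0 °C) gives the neutral diester 2-(4-acetoxyphenyl)-4-oxo-7-{[(2,2,2-trichloroethoxy)sulfonyl]oxy}-4H-chromene-3,5,6-triyl triacetate F5, which is purified on silica. Zn dust and HCO2NH4 in MeOH at rt remove the trichloroethyl group by reductive elimination and deliver 15.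

**Step 3.**
- Risk: Lewis-acid-induced loss of CO from the α-methoxy acylium ion, which would lead to methoxymethylation of anisole, and cleavage of methyl ethers by AlCl3.
- Fallback: it avoids the acylium ion, sets out from 5 and returns at 6. N,O-Dimethylhydroxylamine hydrochloride and Et3N (CH2Cl2, 0 °C) give N,2-dimethoxy-N-methylacetamide F6. Commercial 4-methoxyphenylmagnesium bromide (THF, 0 °C) adds once through the chelated tetrahedral intermediate and gives 6 as a single regioisomer.

**Step 1.**
- Risk: a second iodination at the other ortho position, and oxidative demethylation of the para-methoxyphenol to a quinone by the electrophilic iodine source.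
- Fallback: it reverses the order of protection and halogenation, sets out from 1 and returns at 3. MOMCl and i-Pr2NEt give 1,2,3-trimethoxy-5-(methoxymethoxy)benzene F7. Directed ortho-lithiation (n-BuLi, THF, 0 °C) at the only type of free position, flanked by the acetal and a methoxy group, gives [2,3,4-trimethoxy-6-(methoxymethoxy)phenyl]lithium F8. Iodine at −78 °C converts F8 into 3.

## Further compounds

F1 | step 4 | [2,3,4-trimethoxy-6-(methoxymethoxy)phenyl]magnesium chloride | COCOc1cc(OC)c(OC)c(OC)c1[Mg]Cl
F2 | step 4 | 2,3,4-trimethoxy-6-(methoxymethoxy)benzoic acid | COCOc1cc(OC)c(OC)c(OC)c1C(=O)O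
F3 | step 4 | (1H-imidazol-1-yl)[2,3,4-trimethoxy-6-(methoxymethoxy)phenyl]methanone | COCOc1cc(OC)c(OC)c(OC)c1C(=O)n1ccnc1
F4 | step 8 | 2-(4-acetoxyphenyl)-7-(benzyloxy)-4-oxo-4H-chromene-3,5,6-triyl triacetate | CC(=O)Oc1ccc(-c2oc3cc(OCc4ccccc4)c(OC(C)=O)c(OC(C)=O)c3c(=O)c2OC(C)=O)cc1
F5 | step 9 | 2-(4-acetoxyphenyl)-4-oxo-7-{[(2,2,2-trichloroethoxy)sulfonyl]oxy}-4H-chromene-3,5,6-triyl triacetate | CC(=O)Oc1ccc(-c2oc3cc(OS(=O)(=O)OCC(Cl)(Cl)Cl)c(OC(C)=O)c(OC(C)=O)c3c(=O)c2OC(C)=O)cc1
F6 | step 3 | N,2-dimethoxy-N-methylacetamide | COCC(=O)N(C)OC
F7 | step 1 | 1,2,3-trimethoxy-5-(methoxymethoxy)benzene | COCOc1cc(OC)c(OC)c(OC)c1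
F8 | step 1 | [2,3,4-trimethoxy-6-(methoxymethoxy)phenyl]lithium | COCOc1cc(OC)c(OC)c(OC)c1[Li]
A1 | alternative 1 | 3,6-bis(benzyloxy)-2-[4-(benzyloxy)phenyl]-5,7-dihydroxy-4H-chromen-4-one | O=c1c(OCc2ccccc2)c(-c2ccc(OCc3ccccc3)cc2)oc2cc(O)c(OCc3ccccc3)c(O)c12
A2 | alternative 1 | methyl 2-(benzyloxy)-4-{5-(benzyloxy)-6-[4-(benzyloxy)phenyl]-4-oxo-4H-pyran-2-yl}-3-oxobutanoate | COC(=O)C(OCc1ccccc1)C(=O)Cc1cc(=O)c(OCc2ccccc2)c(-c2ccc(OCc3ccccc3)cc2)o1
A3 | alternative 1 | kojic acid, 5-hydroxy-2-(hydroxymethyl)-4H-pyran-4-one | OCc1cc(=O)c(O)co1
A4 | alternative 2 | 6-hydroxykaempferol (identical with 12) | O=c1c(O)c(-c2ccc(O)cc2)oc2cc(O)c(O)c(O)c12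
A5 | alternative 2 | 5,8-dihydroxy-3,7-dimethoxy-2-(4-methoxyphenyl)-4H-chromen-4-one | COc1ccc(-c2oc3c(O)c(OC)cc(O)c3c(=O)c2OC)cc1
A6 | alternative 2 | 5-hydroxy-3,7-dimethoxy-2-(4-methoxyphenyl)-4H-chromen-4-one | COc1ccc(-c2oc3cc(OC)cc(O)c3c(=O)c2OC)cc1
A7 | alternative 2 | kaempferol, 3,5,7-trihydroxy-2-(4-hydroxyphenyl)-4H-chromen-4-one | O=c1c(O)c(-c2ccc(O)cc2)oc2cc(O)cc(O)c12
A8 | alternative 2 | 3,5,7,8-tetrahydroxy-2-(4-hydroxyphenyl)-4H-chromen-4-one | O=c1c(O)c(-c2ccc(O)cc2)oc2c(O)c(O)cc(O)c12
A9 | alternative 3 | 3-hydroxy-5,6,7-trimethoxy-2-(4-methoxyphenyl)chroman-4-one (mixture of stereoisomers) | COc1ccc(C2Oc3cc(OC)c(OC)c(OC)c3C(=O)C2O)cc1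
A10 | alternative 3 | 2,3,4-trimethoxy-6-[1-(4-methoxyphenyl)-2-oxoethoxy]benzaldehyde (racemic) | COc1ccc(C(C=O)Oc2cc(OC)c(OC)c(OC)c2C=O)cc1
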